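## Structural features

Compound 30 is a germacranolide: a ten-membered carbocycle (C1–C10) trans-fused through C6–C7 to an α-methylene-γ-butyrolactone (O–C6, C7, C11, C12, with C13 as the exocyclic methylene). The carbocycle holds two trisubstituted olefins, C1=C10 carrying the C14 aldehyde (an enal) and C4=C5 carrying the C15 acetoxymethyl group. In both, the two ring bonds are cis to each other, although each is E by the sequence rule because the oxygenated branch outranks the ring methylene. Three stereocentres are contiguous, C6 (R, lactone O–CH), C7 (R, ring fusion) and C8 (R, carbinol carbon), and the C8 oxygen carries (S)-2-methylbutanoate, whose α-carbon is the fourth stereocentre. The fragile groups are the methylene lactone and the enal (Michael acceptors), the allylic acetate and the allylic lactone C6–O bond (ionisable by zerovalent palladium), the α-centre of the ester, and a C8 oxygen that can capture C12 whenever it is free. The real difficulty is to close the ten-membered ring with both olefin geometries defined while C6, C7 and C8 are set relative to one another and the methylene lactone is protected. The lactone has carbon branches on three consecutive ring atoms (C5 on C6, C8 on C7, C13 on C11), which is what remains after β-addition to a γ-substituted butenolide and α-trapping of the enolate; the key step uses this so that the purchased C6 centre sets C7 and C13 enters in masked form in the same operation.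

## Logic of the disconnections

**30 ⇐ 28 (through 29).** The C11=C13 double bond is traced back to C11–H and C13–NMe2. The methylene lactone would not survive hydroboration, palladium, fluoride or amine bases, so it is carried as its dimethylamine adduct. The gain is a saturated, robust lactone for the whole sequence. The demand is a last step mild enough for the enal, two esters and the allylic lactone.

**28 ⇐ 27 ⇐ 26 ⇐ 25.** No skeletal bond is cut; the C14 aldehyde goes back to a silyl-protected allylic alcohol and the C15 acetate to a free alcohol. An enal cannot pass a hydroboration and an allylic acetate cannot pass zerovalent palladium. The demand is that the two primary allylic oxygens stay distinguishable, which is met by silylating C14 from the start and releasing C15 only late.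

**25 ⇐ 23 (through 24).** The ring bond C3–C4 is cut between an sp3 methylene and an olefinic carbon. Both chains then hang from the preformed lactone, and the C4=C5 geometry can be fixed in an acyclic vinyl bromide. The ten-membered ring reduces to a trisubstituted lactone with a terminal diene and a (Z)-bromoalkene. The forward step must hydroborate only the terminal vinyl group and couple with retention at high dilution.

**23 ⇐ 22 ⇐ 21 ⇐ 20 ⇐ 19.** C4–C15 and C4=C5 are cut and C5 is returned to the alcohol level. A 1,1-dibromoalkene made from the C5 aldehyde lets the two C4 substituents enter one after the other, the position trans to C6 first. The demand is trans-selective monocoupling and no epimerisation of the α-acyloxy aldehyde.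

**19 ⇐ 17 + 18, and 17 ⇐ 16.** The C8–O acyl bond is cut, then the C8–H bond. C8 thus becomes a ketone, the oxidation level at which it can enter as an acyl-anion equivalent. The demand is facial control at C8; the two ring neighbours of C7 are too similar for a dependable substrate bias, so reagent control is planned.

**16 ⇐ 15.** The ketone is returned to its dithiane. The unmasking must tolerate a basic amine and a diene.

**15 ⇐ 9 + 11 + 12 (through 13 and 14).** C7–C8 and C11–C13 are cut in one operation. Three components of low complexity result, and one purchased stereocentre (C6) controls C7. The demand is 1,4-addition anti to the C6 branch and C-alkylation of the enolate.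

**11 ⇐ 10; 9 ⇐ 6 + 7 (through 8); 6 ⇐ 5 ⇐ 4 ⇐ 3 ⇐ 1 + 2.** The O–Si bond of 11, the C8–C9 bond of 9 and the C10–C1 bond of 3 are cut. The Baylis–Hillman bond C10–C1 and the allylic transposition that follows fix the C10=C1 geometry under thermodynamic control, so no stereoselective olefination is needed.

## Other disconnections considered

**Alternative 1:** The cut is C5–C6. In the forward sense the open-chain iodoalkenyl aldehyde A2 would be treated with CrCl2 and catalytic NiCl2, so that the C5 vinyl carbon adds to the C6 aldehyde and closes the carbocycle as the allylic alcohol A1; acid would then lactonise the C6 hydroxyl onto the tert-butyl ester.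
- In favour: this type of vinyl–aldehyde closure is among the most dependable for medium carbocycles, it transfers the iodoalkene geometry unchanged, and it uses no palladium, so the allylic C6–O bond is never at risk. On ring-closure reliability it is the better of the two plans.
- Against: C6 is created in the ring-closing event and its configuration depends on a macrocyclic transition state controlled only by C7, whereas in the chosen plan C6 is bought and controls C7. A2 needs C7 and C8 from separate asymmetric steps. C13 still has to be added after lactonisation through a lithium enolate on the ten-membered ring, followed by exchange of three protecting groups.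
- Comparison: structurally it postpones both the lactone and the methylene group; mechanistically it trades catalytic palladium for stoichiometric CrCl2; in step count the route to A2 plus the work after closure should be longer than the chosen sequence.

**Alternative 2:** The cuts are C11–C12 and C12–O. In the forward sense the macrocyclic homopropargylic alcohol A4 would take up CO with PdCl2, SnCl2 and PPh3 to give the methylene lactone A3, which needs only desilylation and acetylation.
- In favour: the methylene lactone is formed directly at its final oxidation level with no amine mask and no late enolate chemistry, and the trans ring fusion follows from C6 and C7 already in place. On this point it is better than the chosen plan, which carries a basic amine through oxidations and palladium steps and spends a final step on unmasking.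
- Against: the step closes only the five-membered ring. A4, with its C6 hydroxyl, C7 ethynyl group, C8 ester and enal, must first be made by another macrocyclisation, with the C6–C7–C8 triad set acyclically. The carbonylation would run beside an enal, an allylic C6–O bond and a Lewis acid.
- Comparison: the end-game is shorter, but the route to A4 is longer and less convergent; the chosen plan sets two stereocentres and two bonds in the step where this alternative sets none.

**Alternative 3:** The cut is C3–C4. In the forward sense 9-BBN would add to the vinyl end of the diene in the iodoalkenyl lactone A6, and Pd(dppf)Cl2 with Cs2CO3 would couple the C3 borane with the C4 iodide to give A5.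
- In favour: this is the same bond and reaction type as step 15 of the chosen route, so the ring-closing risk is equal. A6 carries an iodide where 23 carries a bromide, and has no amine to bind borane and no ester exposed to aqueous base; on these three points the coupling itself is better served.
- Against: as the strategy-defining step it says nothing about the stereotriad. A5 has a saturated lactone, so C13 must be added late through a lithium enolate on the macrocycle, and three protecting groups must then be exchanged.
- Comparison: about seven operations would follow ring closure, against four in the chosen route. If A6 were assembled by the same butenolide addition with a proton quench, this alternative would become the chosen route without its aminomethylation, giving up the installation of C13 at the point where it costs no extra step.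

Key step: step 7

**Remarks on the chemistry**
- Germacrane numbering is used for all intermediates. The (S)-configured centre of 10 is the (6R) centre of 30; only the ranking of its neighbours changes, not its geometry.
- C14 is carried as a tert-butyldiphenylsilyl ether of the allylic alcohol and not as an unsaturated acetal. The basic amine requires an acidic oxidative dithiane cleavage that an enal acetal would not survive, and a liberated enal would compete with the C8 ketone in the reduction.
- The dienyl fragment is built by Baylis–Hillman chemistry from acrolein and methyl acrylate, which fixes the C10=C1 geometry thermodynamically.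
- C8 is set by reagent control, because the two ring neighbours of C7 (C6 and C11) are too alike for a reliable Felkin–Anh prediction.

## Route

Step 1
Reactants: 1 acrolein (prop-2-enal); 2 methyl acrylate
Product: 3 methyl 3-hydroxy-2-methylidenepent-4-enoate (racemic)
Conditions: DABCO (0.2 equiv), excess 2, rt
Reagents that add atoms: none
Why: Morita–Baylis–Hillman reaction: DABCO adds to the acrylate, the zwitterionic enolate attacks the aldehyde carbon of acrolein and loss of the amine restores the acrylate, joining C10 to C1; the carbinol centre is racemic and is erased in step 2.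

Step 2
Reactants: 3 methyl 3-hydroxy-2-methylidenepent-4-enoate
Product: 4 methyl (2Z)-2-(bromomethyl)penta-2,4-dienoate
Conditions: NBS (1.2 equiv), Me2S (1.3 equiv), CH2Cl2, 0 °C → rt
Reagents that add atoms: N-bromosuccinimide, O=C1CCC(=O)N1Br
Why: Bromodimethylsulfonium (Corey–Kim conditions) activates the bis-allylic alcohol and bromide displaces with allylic transposition (SN2') at the acrylate terminus; the conjugated dienoate with the vinyl group trans to the ester, the usual geometry of Baylis–Hillman bromides, is the thermodynamic product and places C9 cis to C2.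

Step 3
Reactants: 4 methyl (2Z)-2-(bromomethyl)penta-2,4-dienoate
Product: 5 (2Z)-2-(bromomethyl)penta-2,4-dien-1-ol
Conditions: i-Bu2AlH (2.2 equiv), CH2Cl2, −78 °C; aq. potassium sodium tartrate
Reagents that add atoms: none
Why: 1,2-Reduction of the conjugated ester by i-Bu2AlH at low temperature; a primary allylic bromide is not reduced under these conditions and the olefin geometry is untouched.

Step 4
Reactants: 5 (2Z)-2-(bromomethyl)penta-2,4-dien-1-ol
Product: 6 {[(2Z)-2-(bromomethyl)penta-2,4-dien-1-yl]oxy}(tert-butyl)diphenylsilane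
Conditions: TBDPSCl, imidazole, CH2Cl2, 0 °C
Reagents that add atoms: tert-butyl(chloro)diphenylsilane, CC(C)(C)[Si](Cl)(c1ccccc1)c1ccccc1
Why: Standard silylation, fast enough at 0 °C to outrun N-alkylation of imidazole by the allylic bromide; this ether keeps C14 at the alcohol level through organolithium, acidic iodine-based and HF·pyridine steps and outlasts the C5 silyl ether.

Step 5
Reactants: 7 1,3-dithiane; 6 {[(2Z)-2-(bromomethyl)penta-2,4-dien-1-yl]oxy}(tert-butyl)diphenylsilane
Product: 9 tert-butyl{[(2E)-2-(1,3-dithian-2-ylmethyl)penta-2,4-dien-1-yl]oxy}diphenylsilane, via 2-lithio-1,3-dithiane 8 (not isolated)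
Conditions: 7, n-BuLi, THF, −30 °C; then 6, −78 → −40 °C
Reagents that add atoms: none
Why: Corey–Seebach alkylation: 2-lithio-1,3-dithiane displaces the primary allylic bromide by direct SN2 substitution at low temperature, forming C8–C9 without disturbing the trisubstituted olefin (the descriptor changes from Z to E only because the ranking at C10 changes).

Step 6
Reactants: 10 (S)-5-(hydroxymethyl)furan-2(5H)-one
Product: 11 (S)-5-{[(tert-butyldimethylsilyl)oxy]methyl}furan-2(5H)-one
Conditions: TBSCl, imidazole, CH2Cl2, 0 °C → rt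
Reagents that add atoms: tert-butyl(chloro)dimethylsilane, CC(C)(C)[Si](C)(C)Cl
Why: Routine silylation of the primary alcohol under conditions too weakly basic to enolise the butenolide, so C6 is not racemised; the bulky silyloxymethyl group becomes the facial shield for step 7.

Step 7
Reactants: 9 tert-butyl{[(2E)-2-(1,3-dithian-2-ylmethyl)penta-2,4-dien-1-yl]oxy}diphenylsilane; 11 (S)-5-{[(tert-butyldimethylsilyl)oxy]methyl}furan-2(5H)-one; 12 Eschenmoser's salt (N,N-dimethylmethaniminium iodide)
Product: 15 (3R,4S,5S)-5-{[(tert-butyldimethylsilyl)oxy]methyl}-4-{2-[(2E)-2-{[(tert-butyldiphenylsilyl)oxy]methyl}penta-2,4-dien-1-yl]-1,3-dithian-2-yl}-3-[(dimethylamino)methyl]oxolan-2-one, via 2-lithiated dithiane 13 (not isolated), via lithium lactone enolate 14 (not isolated)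
Conditions: t-BuLi (1.05 equiv), THF/HMPA 9:1, −78 °C, 10 min; 11, −78 °C; 12 (2 equiv), −78 → 0 °C
Reagents that add atoms: none
Why: t-BuLi removes the C2 proton of the dithiane to give 13, whose HMPA-solvated ion pair adds to C7 of the butenolide in the 1,4 mode and forms C7–C8; the lithium lactone enolate 14 is then C-aminomethylated at C11 by the iminium ion of 12 (Mannich reaction), forming C11–C13. The closest known reaction type is the tandem conjugate addition of 2-lithio-1,3-dithianes to γ-substituted butenolides with in-situ trapping of the enolate by a carbon electrophile, joined to the α-aminomethylation of lactone enolates with Eschenmoser's salt. No ring is closed. C7 is controlled by C6: the carbanion approaches the flat butenolide on the face opposite the silyloxymethyl group and gives the 6,7-trans product. C11 is controlled by C7: the iminium ion approaches the enolate anti to the bulky dithianyl branch and gives the 7,11-trans product, and since C11 becomes trigonal again in step 19 only the C6-to-C7 relay has to last. The step needs 1,4- over 1,2-addition, addition over γ-deprotonation of the butenolide, and C- over O-alkylation of the enolate; HMPA, the soft sulfur-stabilised tertiary carbanion, −78 °C and the strongly electrophilic iminium salt are chosen to secure these. Substrate 9 carries no electrophilic or acidic site other than the dithiane C–H, and the short metalation at −78 °C is meant to outrun attack of t-BuLi on the diene.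

Step 8
Reactants: 15 (3R,4S,5S)-5-{[(tert-butyldimethylsilyl)oxy]methyl}-4-{2-[(2E)-2-{[(tert-butyldiphenylsilyl)oxy]methyl}penta-2,4-dien-1-yl]-1,3-dithian-2-yl}-3-[(dimethylamino)methyl]oxolan-2-one
Product: 16 (3R,4S,5S)-5-{[(tert-butyldimethylsilyl)oxy]methyl}-4-[(3E)-3-{[(tert-butyldiphenylsilyl)oxy]methyl}hexa-3,5-dienoyl]-3-[(dimethylamino)methyl]oxolan-2-one
Conditions: PhI(OCOCF3)2 (1.5 equiv), CF3CO2H (3 equiv), MeCN/H2O 9:1, 0 °C, 10 min; aq. NaHCO3
Reagents that add atoms: water, O
Why: Oxidative dethioacetalisation with a hypervalent iodine reagent (Stork–Zhao conditions): sulfur is oxidised, the ring opens to a thionium ion and water supplies the carbonyl oxygen; the added acid keeps the tertiary amine protonated and inert to the oxidant, and the short cold exposure should spare the diene and both silyl ethers.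

Step 9
Reactants: 16 (3R,4S,5S)-5-{[(tert-butyldimethylsilyl)oxy]methyl}-4-[(3E)-3-{[(tert-butyldiphenylsilyl)oxy]methyl}hexa-3,5-dienoyl]-3-[(dimethylamino)methyl]oxolan-2-one
Product: 17 (3R,4R,5S)-5-{[(tert-butyldimethylsilyl)oxy]methyl}-4-[(1R,3E)-3-{[(tert-butyldiphenylsilyl)oxy]methyl}-1-hydroxyhexa-3,5-dien-1-yl]-3-[(dimethylamino)methyl]oxolan-2-one
Conditions: (S)-2-methyl-CBS-oxazaborolidine (1.0 equiv), catecholborane (3 equiv), toluene/CH2Cl2, −78 → −40 °C; MeOH, pH 7 buffer
Reagents that add atoms: none
Why: Corey–Bakshi–Shibata reduction: the oxazaborolidine binds the ketone with the branched C7 as the large and the C9 methylene as the small group, so the (S)-reagent should deliver hydride to give the (8R)-alcohol by reagent control. Catecholborane is neutral, so the β,γ-unsaturated, β-acyloxy ketone is neither isomerised nor eliminated; the excess covers borane bound by the amine.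

Step 10
Reactants: 17 (3R,4R,5S)-5-{[(tert-butyldimethylsilyl)oxy]methyl}-4-[(1R,3E)-3-{[(tert-butyldiphenylsilyl)oxy]methyl}-1-hydroxyhexa-3,5-dien-1-yl]-3-[(dimethylamino)methyl]oxolan-2-one; 18 (S)-2-methylbutanoic acid
Product: 19 (1R,3E)-1-[(2S,3R,4R)-2-{[(tert-butyldimethylsilyl)oxy]methyl}-4-[(dimethylamino)methyl]-5-oxooxolan-3-yl]-3-{[(tert-butyldiphenylsilyl)oxy]methyl}hexa-3,5-dien-1-yl (2S)-2-methylbutanoate
Conditions: 18 (1.5 equiv), EDC·HCl, DMAP, CH2Cl2, 0 °C → rt
Reagents that add atoms: none
Why: Steglich esterification proceeds with retention at C8 and without enolising the α-centre of the acid; acylation also ends the possibility that the C8 hydroxyl opens the lactone at C12.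

Step 11
Reactants: 19 (1R,3E)-1-[(2S,3R,4R)-2-{[(tert-butyldimethylsilyl)oxy]methyl}-4-[(dimethylamino)methyl]-5-oxooxolan-3-yl]-3-{[(tert-butyldiphenylsilyl)oxy]methyl}hexa-3,5-dien-1-yl (2S)-2-methylbutanoate
Product: 20 (1R,3E)-3-{[(tert-butyldiphenylsilyl)oxy]methyl}-1-[(2S,3R,4R)-4-[(dimethylamino)methyl]-2-(hydroxymethyl)-5-oxooxolan-3-yl]hexa-3,5-dien-1-yl (2S)-2-methylbutanoate
Conditions: HF·pyridine, pyridine, THF, 0 °C → rt
Reagents that add atoms: none
Why: Buffered HF·pyridine cleaves a primary tert-butyldimethylsilyl ether much faster than a tert-butyldiphenylsilyl ether; the medium is not basic, so neither acyl migration nor retro-Michael loss of dimethylamine is expected.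

Step 12
Reactants: 20 (1R,3E)-3-{[(tert-butyldiphenylsilyl)oxy]methyl}-1-[(2S,3R,4R)-4-[(dimethylamino)methyl]-2-(hydroxymethyl)-5-oxooxolan-3-yl]hexa-3,5-dien-1-yl (2S)-2-methylbutanoate
Product: 21 (1R,3E)-3-{[(tert-butyldiphenylsilyl)oxy]methyl}-1-[(2S,3R,4R)-4-[(dimethylamino)methyl]-2-formyl-5-oxooxolan-3-yl]hexa-3,5-dien-1-yl (2S)-2-methylbutanoate
Conditions: Dess–Martin periodinane, CH2Cl2, 0 °C → rt; used crude
Reagents that add atoms: none
Why: Dess–Martin oxidation gives the α-acyloxy aldehyde without added base, which should avoid epimerisation at C6; the aldehyde is taken on at once.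

Step 13
Reactants: 21 (1R,3E)-3-{[(tert-butyldiphenylsilyl)oxy]methyl}-1-[(2S,3R,4R)-4-[(dimethylamino)methyl]-2-formyl-5-oxooxolan-3-yl]hexa-3,5-dien-1-yl (2S)-2-methylbutanoate
Product: 22 (1R,3E)-3-{[(tert-butyldiphenylsilyl)oxy]methyl}-1-[(2S,3R,4R)-2-(2,2-dibromoethenyl)-4-[(dimethylamino)methyl]-5-oxooxolan-3-yl]hexa-3,5-dien-1-yl (2S)-2-methylbutanoate
Conditions: CBr4, PPh3, Zn dust, CH2Cl2, rt (reagent preformed); then 21, 0 °C → rt
Reagents that add atoms: carbon tetrabromide, BrC(Br)(Br)Br
Why: Ramirez dibromo-olefination (first stage of the Corey–Fuchs sequence): the preformed, non-basic ylide Ph3P=CBr2 converts the aldehyde into the 1,1-dibromoalkene, installing C4 with two distinguishable C–Br bonds and leaving C6 untouched.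

Step 14
Reactants: 22 (1R,3E)-3-{[(tert-butyldiphenylsilyl)oxy]methyl}-1-[(2S,3R,4R)-2-(2,2-dibromoethenyl)-4-[(dimethylamino)methyl]-5-oxooxolan-3-yl]hexa-3,5-dien-1-yl (2S)-2-methylbutanoate
Product: 23 (1R,3E)-1-[(2S,3R,4R)-2-[(1Z)-2-bromo-3-hydroxyprop-1-en-1-yl]-4-[(dimethylamino)methyl]-5-oxooxolan-3-yl]-3-{[(tert-butyldiphenylsilyl)oxy]methyl}hexa-3,5-dien-1-yl (2S)-2-methylbutanoate
Conditions: Bu3SnCH2OH (1.5 equiv), Pd2(dba)3 (5 mol %), P(2-furyl)3 (20 mol %), toluene, 80 °C
Reagents that add atoms: (tributylstannyl)methanol, CCCC[Sn](CCCC)(CCCC)CO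
Why: Stille coupling: zerovalent palladium inserts preferentially into the less hindered C–Br bond trans to the C6 substituent, as in trans-selective monocouplings of 1,1-dibromoalkenes, and the hydroxymethyl group is transferred from tin. C15 therefore ends trans to C6 and the remaining bromine cis, the geometry required for ring closure.

Step 15
Reactants: 23 (1R,3E)-1-[(2S,3R,4R)-2-[(1Z)-2-bromo-3-hydroxyprop-1-en-1-yl]-4-[(dimethylamino)methyl]-5-oxooxolan-3-yl]-3-{[(tert-butyldiphenylsilyl)oxy]methyl}hexa-3,5-dien-1-yl (2S)-2-methylbutanoate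
Product: 25 (3R,3aR,4R,6E,10E,11aR)-6-{[(tert-butyldiphenylsilyl)oxy]methyl}-3-[(dimethylamino)methyl]-10-(hydroxymethyl)-2-oxo-2,3,3a,4,5,8,9,11a-octahydrocyclodeca[b]furan-4-yl (2S)-2-methylbutanoate, via B-alkyl-9-BBN borane 24 (not isolated)
Conditions: 9-BBN (3 equiv), THF, 0 °C → rt; then slow addition to Pd(dppf)Cl2 (20 mol %), AsPh3 (20 mol %), Cs2CO3 (3 equiv), DMF/THF/H2O, 50 °C, 1 mM
Reagents that add atoms: none
Why: 9-BBN adds anti-Markovnikov to the only unhindered terminal alkene, the vinyl end of the diene, and the B-alkyl Suzuki–Miyaura coupling joins C3 to C4 with retention of the bromoalkene geometry under high dilution. The amine-masked lactone offers no competing alkene, and the free C15 hydroxyl is only transiently borylated by the excess reagent.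

Step 16
Reactants: 25 (3R,3aR,4R,6E,10E,11aR)-6-{[(tert-butyldiphenylsilyl)oxy]methyl}-3-[(dimethylamino)methyl]-10-(hydroxymethyl)-2-oxo-2,3,3a,4,5,8,9,11a-octahydrocyclodeca[b]furan-4-yl (2S)-2-methylbutanoate
Product: 26 (3R,3aR,4R,6E,10E,11aR)-10-[(acetyloxy)methyl]-6-{[(tert-butyldiphenylsilyl)oxy]methyl}-3-[(dimethylamino)methyl]-2-oxo-2,3,3a,4,5,8,9,11a-octahydrocyclodeca[b]furan-4-yl (2S)-2-methylbutanoate
Conditions: Ac2O, pyridine, DMAP (cat.), CH2Cl2, 0 °C
Reagents that add atoms: acetic anhydride, CC(=O)OC(C)=O
Why: Acetylation of the only free hydroxyl group; it is placed after both palladium steps so that no allylic acetate meets zerovalent palladium.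

Step 17
Reactants: 26 (3R,3aR,4R,6E,10E,11aR)-10-[(acetyloxy)methyl]-6-{[(tert-butyldiphenylsilyl)oxy]methyl}-3-[(dimethylamino)methyl]-2-oxo-2,3,3a,4,5,8,9,11a-octahydrocyclodeca[b]furan-4-yl (2S)-2-methylbutanoate
Product: 27 (3R,3aR,4R,6E,10E,11aR)-10-[(acetyloxy)methyl]-3-[(dimethylamino)methyl]-6-(hydroxymethyl)-2-oxo-2,3,3a,4,5,8,9,11a-octahydrocyclodeca[b]furan-4-yl (2S)-2-methylbutanoate
Conditions: Bu4NF, AcOH (1:1), THF, 0 °C → rt
Reagents that add atoms: none
Why: Fluoride-mediated desilylation, buffered with acetic acid so that the esters, the lactone and the β-amino lactone are not exposed to basic fluoride.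

Step 18
Reactants: 27 (3R,3aR,4R,6E,10E,11aR)-10-[(acetyloxy)methyl]-3-[(dimethylamino)methyl]-6-(hydroxymethyl)-2-oxo-2,3,3a,4,5,8,9,11a-octahydrocyclodeca[b]furan-4-yl (2S)-2-methylbutanoate
Product: 28 (3R,3aR,4R,6E,10E,11aR)-10-[(acetyloxy)methyl]-3-[(dimethylamino)methyl]-6-formyl-2-oxo-2,3,3a,4,5,8,9,11a-octahydrocyclodeca[b]furan-4-yl (2S)-2-methylbutanoate
Conditions: MnO2 (activated, excess), CH2Cl2, rt
Reagents that add atoms: none
Why: MnO2 oxidises allylic alcohols selectively to enals without over-oxidation; no other hydroxyl is present and the C1=C10 geometry is retained.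

Step 19
Reactants: 28 (3R,3aR,4R,6E,10E,11aR)-10-[(acetyloxy)methyl]-3-[(dimethylamino)methyl]-6-formyl-2-oxo-2,3,3a,4,5,8,9,11a-octahydrocyclodeca[b]furan-4-yl (2S)-2-methylbutanoate
Product: 30 (3aR,4R,6E,10E,11aR)-10-[(acetyloxy)methyl]-6-formyl-3-methylidene-2-oxo-2,3,3a,4,5,8,9,11a-octahydrocyclodeca[b]furan-4-yl (2S)-2-methylbutanoate, via trimethylammonium iodide 29 (not isolated)
Conditions: MeI (excess), THF, rt; then sat. aq. NaHCO3, EtOAc, rt
Reagents that add atoms: none
Why: Quaternisation of the dimethylamino group and E1cB (Hofmann-type) loss of trimethylamine under bicarbonate unveils the α-methylene lactone at the very end, the standard unmasking of amine adducts of α-methylene lactones; the conditions are mild enough for the enal, both esters and the allylic lactone.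

## Compound list

1 | acrolein (prop-2-enal) | C=CC=O | starting material
2 | methyl acrylate | C=CC(=O)OC | starting material
3 | methyl 3-hydroxy-2-methylidenepent-4-enoate (racemic) | C=CC(O)C(=C)C(=O)OC | intermediate
4 | methyl (2Z)-2-(bromomethyl)penta-2,4-dienoate | BrC/C(C(=O)OC)=C\C=C | intermediate
5 | (2Z)-2-(bromomethyl)penta-2,4-dien-1-ol | BrC/C(CO)=C\C=C | intermediate
6 | {[(2Z)-2-(bromomethyl)penta-2,4-dien-1-yl]oxy}(tert-butyl)diphenylsilane | BrC/C(CO[Si](c1ccccc1)(c1ccccc1)C(C)(C)C)=C\C=C | intermediate
7 | 1,3-dithiane | C1CSCSC1 | starting material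
8 | 2-lithio-1,3-dithiane (not isolated) | [Li]C1SCCCS1 | intermediate
9 | tert-butyl{[(2E)-2-(1,3-dithian-2-ylmethyl)penta-2,4-dien-1-yl]oxy}diphenylsilane | C(C1SCCCS1)/C(CO[Si](c2ccccc2)(c2ccccc2)C(C)(C)C)=C\C=C | intermediate
10 | (S)-5-(hydroxymethyl)furan-2(5H)-one | O=C1C=C[C@@H](CO)O1 | starting material
11 | (S)-5-{[(tert-butyldimethylsilyl)oxy]methyl}furan-2(5H)-one | O=C1C=C[C@@H](CO[Si](C)(C)C(C)(C)C)O1 | intermediate
12 | Eschenmoser's salt (N,N-dimethylmethaniminium iodide) | C=[N+](C)C.[I-] | starting material
13 | 2-lithio derivative of 9 (not isolated) | [Li]C1(SCCCS1)C/C(CO[Si](c2ccccc2)(c2ccccc2)C(C)(C)C)=C\C=C | intermediate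
14 | lithium enolate of the 6,7-trans conjugate adduct (not isolated) | [Li]OC1=C[C@H](C2(SCCCS2)C/C(CO[Si](c3ccccc3)(c3ccccc3)C(C)(C)C)=C\C=C)[C@@H](CO[Si](C)(C)C(C)(C)C)O1 | intermediate
15 | (3R,4S,5S)-5-{[(tert-butyldimethylsilyl)oxy]methyl}-4-{2-[(2E)-2-{[(tert-butyldiphenylsilyl)oxy]methyl}penta-2,4-dien-1-yl]-1,3-dithian-2-yl}-3-[(dimethylamino)methyl]oxolan-2-one | CN(C)C[C@@H]1C(=O)O[C@H](CO[Si](C)(C)C(C)(C)C)[C@H]1C2(SCCCS2)C/C(CO[Si](c3ccccc3)(c3ccccc3)C(C)(C)C)=C\C=C | intermediate
16 | (3R,4S,5S)-5-{[(tert-butyldimethylsilyl)oxy]methyl}-4-[(3E)-3-{[(tert-butyldiphenylsilyl)oxy]methyl}hexa-3,5-dienoyl]-3-[(dimethylamino)methyl]oxolan-2-one | CN(C)C[C@@H]1C(=O)O[C@H](CO[Si](C)(C)C(C)(C)C)[C@H]1C(=O)C/C(CO[Si](c2ccccc2)(c2ccccc2)C(C)(C)C)=C\C=C | intermediate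
17 | (3R,4R,5S)-5-{[(tert-butyldimethylsilyl)oxy]methyl}-4-[(1R,3E)-3-{[(tert-butyldiphenylsilyl)oxy]methyl}-1-hydroxyhexa-3,5-dien-1-yl]-3-[(dimethylamino)methyl]oxolan-2-one | CN(C)C[C@@H]1C(=O)O[C@H](CO[Si](C)(C)C(C)(C)C)[C@H]1[C@H](O)C/C(CO[Si](c2ccccc2)(c2ccccc2)C(C)(C)C)=C\C=C | intermediate
18 | (S)-2-methylbutanoic acid | CC[C@H](C)C(=O)O | starting material
19 | (1R,3E)-1-[(2S,3R,4R)-2-{[(tert-butyldimethylsilyl)oxy]methyl}-4-[(dimethylamino)methyl]-5-oxooxolan-3-yl]-3-{[(tert-butyldiphenylsilyl)oxy]methyl}hexa-3,5-dien-1-yl (2S)-2-methylbutanoate | CN(C)C[C@@H]1C(=O)O[C@H](CO[Si](C)(C)C(C)(C)C)[C@H]1[C@H](OC(=O)[C@@H](C)CC)C/C(CO[Si](c2ccccc2)(c2ccccc2)C(C)(C)C)=C\C=C | intermediate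
20 | (1R,3E)-3-{[(tert-butyldiphenylsilyl)oxy]methyl}-1-[(2S,3R,4R)-4-[(dimethylamino)methyl]-2-(hydroxymethyl)-5-oxooxolan-3-yl]hexa-3,5-dien-1-yl (2S)-2-methylbutanoate | CN(C)C[C@@H]1C(=O)O[C@H](CO)[C@H]1[C@H](OC(=O)[C@@H](C)CC)C/C(CO[Si](c2ccccc2)(c2ccccc2)C(C)(C)C)=C\C=C | intermediate
21 | (1R,3E)-3-{[(tert-butyldiphenylsilyl)oxy]methyl}-1-[(2S,3R,4R)-4-[(dimethylamino)methyl]-2-formyl-5-oxooxolan-3-yl]hexa-3,5-dien-1-yl (2S)-2-methylbutanoate | CN(C)C[C@@H]1C(=O)O[C@H](C=O)[C@H]1[C@H](OC(=O)[C@@H](C)CC)C/C(CO[Si](c2ccccc2)(c2ccccc2)C(C)(C)C)=C\C=C | intermediate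
22 | (1R,3E)-3-{[(tert-butyldiphenylsilyl)oxy]methyl}-1-[(2S,3R,4R)-2-(2,2-dibromoethenyl)-4-[(dimethylamino)methyl]-5-oxooxolan-3-yl]hexa-3,5-dien-1-yl (2S)-2-methylbutanoate | CN(C)C[C@@H]1C(=O)O[C@H](C=C(Br)Br)[C@H]1[C@H](OC(=O)[C@@H](C)CC)C/C(CO[Si](c2ccccc2)(c2ccccc2)C(C)(C)C)=C\C=C | intermediate
23 | (1R,3E)-1-[(2S,3R,4R)-2-[(1Z)-2-bromo-3-hydroxyprop-1-en-1-yl]-4-[(dimethylamino)methyl]-5-oxooxolan-3-yl]-3-{[(tert-butyldiphenylsilyl)oxy]methyl}hexa-3,5-dien-1-yl (2S)-2-methylbutanoate | CN(C)C[C@@H]1C(=O)O[C@H](/C=C(\Br)CO)[C@H]1[C@H](OC(=O)[C@@H](C)CC)C/C(CO[Si](c2ccccc2)(c2ccccc2)C(C)(C)C)=C\C=C | intermediate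
24 | C3 B-alkyl-9-borabicyclo[3.3.1]nonane adduct of 23 (not isolated) | CN(C)C[C@@H]1C(=O)O[C@H](/C=C(\Br)CO)[C@H]1[C@H](OC(=O)[C@@H](C)CC)C/C(CO[Si](c2ccccc2)(c2ccccc2)C(C)(C)C)=C\CCB2C3CCCC2CCC3 | intermediate
25 | (3R,3aR,4R,6E,10E,11aR)-6-{[(tert-butyldiphenylsilyl)oxy]methyl}-3-[(dimethylamino)methyl]-10-(hydroxymethyl)-2-oxo-2,3,3a,4,5,8,9,11a-octahydrocyclodeca[b]furan-4-yl (2S)-2-methylbutanoate | CN(C)C[C@@H]1C(=O)O[C@@H]2/C=C(/CO)CC/C=C(/CO[Si](c3ccccc3)(c3ccccc3)C(C)(C)C)C[C@@H](OC(=O)[C@@H](C)CC)[C@@H]12 | intermediate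
26 | (3R,3aR,4R,6E,10E,11aR)-10-[(acetyloxy)methyl]-6-{[(tert-butyldiphenylsilyl)oxy]methyl}-3-[(dimethylamino)methyl]-2-oxo-2,3,3a,4,5,8,9,11a-octahydrocyclodeca[b]furan-4-yl (2S)-2-methylbutanoate | CN(C)C[C@@H]1C(=O)O[C@@H]2/C=C(/COC(C)=O)CC/C=C(/CO[Si](c3ccccc3)(c3ccccc3)C(C)(C)C)C[C@@H](OC(=O)[C@@H](C)CC)[C@@H]12 | intermediate
27 | (3R,3aR,4R,6E,10E,11aR)-10-[(acetyloxy)methyl]-3-[(dimethylamino)methyl]-6-(hydroxymethyl)-2-oxo-2,3,3a,4,5,8,9,11a-octahydrocyclodeca[b]furan-4-yl (2S)-2-methylbutanoate | CN(C)C[C@@H]1C(=O)O[C@@H]2/C=C(/COC(C)=O)CC/C=C(/CO)C[C@@H](OC(=O)[C@@H](C)CC)[C@@H]12 | intermediate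
28 | (3R,3aR,4R,6E,10E,11aR)-10-[(acetyloxy)methyl]-3-[(dimethylamino)methyl]-6-formyl-2-oxo-2,3,3a,4,5,8,9,11a-octahydrocyclodeca[b]furan-4-yl (2S)-2-methylbutanoate | CN(C)C[C@@H]1C(=O)O[C@@H]2/C=C(/COC(C)=O)CC/C=C(/C=O)C[C@@H](OC(=O)[C@@H](C)CC)[C@@H]12 | intermediate
29 | N-methyl quaternary ammonium iodide of 28 (not isolated) | C[N+](C)(C)C[C@@H]1C(=O)O[C@@H]2/C=C(/COC(C)=O)CC/C=C(/C=O)C[C@@H](OC(=O)[C@@H](C)CC)[C@@H]12.[I-] | intermediate
30 | (3aR,4R,6E,10E,11aR)-10-[(acetyloxy)methyl]-6-formyl-3-methylidene-2-oxo-2,3,3a,4,5,8,9,11a-octahydrocyclodeca[b]furan-4-yl (2S)-2-methylbutanoate | C=C1C(=O)O[C@@H]2/C=C(/COC(C)=O)CC/C=C(/C=O)C[C@@H](OC(=O)[C@@H](C)CC)[C@@H]12 | target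

## Step count and least certain steps

Total: 19 steps. Longest linear sequence: 18 steps (steps 1–5, then 7–19); step 6 is the one-step side branch.

**Step 7 (key step).** The most likely failure is attack of t-BuLi on the conjugated diene, or metalation at the pentadienylic C9 methylene, in competition with metalation at the dithiane carbon; 1,2-addition and γ-deprotonation of the butenolide are secondary risks. Fallback: the anion is made by tin–lithium exchange and not by deprotonation. It sets out from 7 and 6. Lithiated 7 (that is, 8) is quenched with Bu3SnCl to give 2-(tributylstannyl)-1,3-dithiane F1. LiN(i-Pr)2, which metalates at carbon without cleaving the C–Sn bond, converts it into 2-lithio-2-(tributylstannyl)-1,3-dithiane F2, and alkylation with 6 gives the 2-stannyl analogue of 9, F3. Treatment of F3 with n-BuLi at −78 °C exchanges tin for lithium within minutes and delivers 13 with no strong base left for the diene; 13 then reacts with 11 and 12 as in step 7, and the route is rejoined at 15.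

**Step 8.** Oxidation of the amine or the diene by the iodine reagent, or acid-promoted migration of the C10=C1 olefin into conjugation with the new ketone, may erode the material. Fallback: alkylative instead of oxidative cleavage, setting out from 15. MeI and CaCO3 in aqueous MeCN methylate both sulfur and nitrogen; the dithiane is hydrolysed and the ammonium group eliminates, giving the α-methylene lactone ketone F4. Conjugate addition of Me2NH (THF, 0 °C) masks the methylene group again and returns to the route at 16; a C11 epimer would serve equally, since C11 becomes trigonal in step 19.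

**Step 9.** Poor or reversed facial selectivity is the main risk, if the inherent bias of the substrate opposes the reagent; binding of borane by the amine and lactone migration to the free C8 hydroxyl are further risks. Fallback: substrate control followed by stereochemical correction, setting out from 16. Reduction with NaBH4 and CeCl3·7H2O in MeOH at −78 °C is used instead, and if the (8S)-alcohol F5 is the main product it is esterified with 18 under Mitsunobu conditions (PPh3, diisopropyl azodicarboxylate), which inverts C8 and returns to the route at 19.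

**Step 14.** Slow transmetalation of the sp3 stannane may lead to loss of trans-selectivity, double coupling, or ionisation of the allylic C6–O bond by zerovalent palladium. Fallback: C4 and C15 are brought in as a two-carbon unit, setting out from 21. Wittig reaction with Ph3P=CHCHO gives the (E)-enal F6. α-Iodination by addition–elimination (I2, catalytic DMAP, K2CO3, THF/H2O) gives the (Z)-α-iodoenal F7. Reduction with NaBH4 and CeCl3·7H2O gives the iodo analogue of 23, F8. Under the conditions of step 15 this is hydroborated to the borane F9 and cyclised, returning to the route at 25.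

**Step 15.** Oligomerisation, protodeboronation, or slow oxidative addition into the hindered cis C–Br bond may outpace closure of the ten-membered ring, and the aqueous base may open the lactone reversibly. Fallback: the ring is closed at C4=C5 by olefin metathesis, setting out from 19.
- Hydroboration of 19 with 9-BBN gives the borane F10, which is coupled in the same flask with 2-bromoprop-2-en-1-ol (Pd(dppf)Cl2, Cs2CO3) to the 1,1-disubstituted allylic alcohol F11.
- Acetylation gives F12, HF·pyridine frees the C5 alcohol F13, and Dess–Martin oxidation gives the aldehyde F14.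
- Methylenation with Zn, CH2Br2 and TiCl4 gives the C6 vinyl compound F15.
- Ring-closing metathesis with (H2IMes)(PCy3)Cl2Ru=CHPh at high dilution, with TsOH added to protonate the amine, should form the ring-cis C4=C5 olefin and returns to the route at 26.

## Further compounds

F1 | step 7 | 2-(tributylstannyl)-1,3-dithiane | CCCC[Sn](CCCC)(CCCC)C1SCCCS1
F2 | step 7 | 2-lithio-2-(tributylstannyl)-1,3-dithiane | [Li]C1(SCCCS1)[Sn](CCCC)(CCCC)CCCC
F3 | step 7 | tert-butyl{[(2E)-2-{[2-(tributylstannyl)-1,3-dithian-2-yl]methyl}penta-2,4-dien-1-yl]oxy}diphenylsilane | CCCC[Sn](CCCC)(CCCC)C1(SCCCS1)C/C(CO[Si](c2ccccc2)(c2ccccc2)C(C)(C)C)=C\C=C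
F4 | step 8 | (4S,5S)-5-{[(tert-butyldimethylsilyl)oxy]methyl}-4-[(3E)-3-{[(tert-butyldiphenylsilyl)oxy]methyl}hexa-3,5-dienoyl]-3-methylideneoxolan-2-one | C=C1C(=O)O[C@H](CO[Si](C)(C)C(C)(C)C)[C@H]1C(=O)C/C(CO[Si](c2ccccc2)(c2ccccc2)C(C)(C)C)=C\C=C
F5 | step 9 | C8 epimer of 17, (1S)-configured carbinol | CN(C)C[C@@H]1C(=O)O[C@H](CO[Si](C)(C)C(C)(C)C)[C@H]1[C@@H](O)C/C(CO[Si](c2ccccc2)(c2ccccc2)C(C)(C)C)=C\C=C
F6 | step 14 | (E)-enal from 21, C6–CH=CH–CHO | CN(C)C[C@@H]1C(=O)O[C@H](/C=C/C=O)[C@H]1[C@H](OC(=O)[C@@H](C)CC)C/C(CO[Si](c2ccccc2)(c2ccccc2)C(C)(C)C)=C\C=C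
F7 | step 14 | (Z)-α-iodoenal, iodine cis to C6 | CN(C)C[C@@H]1C(=O)O[C@H](/C=C(\I)C=O)[C@H]1[C@H](OC(=O)[C@@H](C)CC)C/C(CO[Si](c2ccccc2)(c2ccccc2)C(C)(C)C)=C\C=C
F8 | step 14 | analogue of 23 with iodine in place of bromine | CN(C)C[C@@H]1C(=O)O[C@H](/C=C(\I)CO)[C@H]1[C@H](OC(=O)[C@@H](C)CC)C/C(CO[Si](c2ccccc2)(c2ccccc2)C(C)(C)C)=C\C=C
F9 | step 14 | C3 B-alkyl-9-borabicyclo[3.3.1]nonane adduct of F8 | CN(C)C[C@@H]1C(=O)O[C@H](/C=C(\I)CO)[C@H]1[C@H](OC(=O)[C@@H](C)CC)C/C(CO[Si](c2ccccc2)(c2ccccc2)C(C)(C)C)=C\CCB2C3CCCC2CCC3
F10 | step 15 | C3 B-alkyl-9-borabicyclo[3.3.1]nonane adduct of 19 | CN(C)C[C@@H]1C(=O)O[C@H](CO[Si](C)(C)C(C)(C)C)[C@H]1[C@H](OC(=O)[C@@H](C)CC)C/C(CO[Si](c2ccccc2)(c2ccccc2)C(C)(C)C)=C\CCB2C3CCCC2CCC3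
F11 | step 15 | coupling product of F10 with 2-bromoprop-2-en-1-ol, C4 methylidene with C15 hydroxyl | CN(C)C[C@@H]1C(=O)O[C@H](CO[Si](C)(C)C(C)(C)C)[C@H]1[C@H](OC(=O)[C@@H](C)CC)C/C(CO[Si](c2ccccc2)(c2ccccc2)C(C)(C)C)=C\CCC(=C)CO
F12 | step 15 | C15 acetate of F11 | CN(C)C[C@@H]1C(=O)O[C@H](CO[Si](C)(C)C(C)(C)C)[C@H]1[C@H](OC(=O)[C@@H](C)CC)C/C(CO[Si](c2ccccc2)(c2ccccc2)C(C)(C)C)=C\CCC(=C)COC(C)=O
F13 | step 15 | C5 primary alcohol from F12 | CN(C)C[C@@H]1C(=O)O[C@H](CO)[C@H]1[C@H](OC(=O)[C@@H](C)CC)C/C(CO[Si](c2ccccc2)(c2ccccc2)C(C)(C)C)=C\CCC(=C)COC(C)=O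
F14 | step 15 | C5 aldehyde from F13 | CN(C)C[C@@H]1C(=O)O[C@H](C=O)[C@H]1[C@H](OC(=O)[C@@H](C)CC)C/C(CO[Si](c2ccccc2)(c2ccccc2)C(C)(C)C)=C\CCC(=C)COC(C)=O
F15 | step 15 | C6 vinyl metathesis precursor from F14 | CN(C)C[C@@H]1C(=O)O[C@H](C=C)[C@H]1[C@H](OC(=O)[C@@H](C)CC)C/C(CO[Si](c2ccccc2)(c2ccccc2)C(C)(C)C)=C\CCC(=C)COC(C)=O
A1 | alternative 1 | ten-membered C6 allylic alcohol with open tert-butyl ester (C8 silyl ether, C15 4-methoxybenzyl ether, C14 dimethyl acetal; C6, C7, C8 as in 30) | O[C@@H]1/C=C(/COCc2ccc(OC)cc2)CC/C=C(/C(OC)OC)C[C@@H](O[Si](C)(C)C(C)(C)C)[C@H]1CC(=O)OC(C)(C)C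
A2 | alternative 1 | open-chain C5 iodoalkene (iodine cis to C3) with C6 aldehyde | I/C=C(/COCc1ccc(OC)cc1)CC/C=C(/C(OC)OC)C[C@@H](O[Si](C)(C)C(C)(C)C)[C@H](C=O)CC(=O)OC(C)(C)C
A3 | alternative 2 | C15 tert-butyldimethylsilyl ether of the deacetyl analogue of 30 | C=C1C(=O)O[C@@H]2/C=C(/CO[Si](C)(C)C(C)(C)C)CC/C=C(/C=O)C[C@@H](OC(=O)[C@@H](C)CC)[C@@H]12
A4 | alternative 2 | macrocyclic C6 alcohol with C7 ethynyl group | O[C@@H]1/C=C(/CO[Si](C)(C)C(C)(C)C)CC/C=C(/C=O)C[C@@H](OC(=O)[C@@H](C)CC)[C@H]1C#C
A5 | alternative 3 | ten-membered carbocycle fused to the saturated lactone (C8 silyl ether, C15 4-methoxybenzyl ether, C14 dimethyl acetal) | C1C(=O)O[C@@H]2/C=C(/COCc3ccc(OC)cc3)CC/C=C(/C(OC)OC)C[C@@H](O[Si](C)(C)C(C)(C)C)[C@@H]12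
A6 | alternative 3 | saturated lactone with C6 (Z)-iodoalkenyl branch and C7 dienyl branch | C1C(=O)O[C@H](/C=C(\I)COCc2ccc(OC)cc2)[C@H]1[C@H](O[Si](C)(C)C(C)(C)C)C/C(C(OC)OC)=C\C=C
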